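**Plan**
- Ring A is numbered C1 (carries the CH2CH2 bridge to the 3-hydroxyphenyl ring), C2 and C6 (the two 4-hydroxybenzyl groups), C3 (OH), C4 (H), C5 (OMe). Apart from one O-methyl it is a constitutionally symmetric 4,6-dibenzyl-5-alkylresorcinol, that is, an aromatised cyclohexane-1,3-dione.
- Retrosynthesis: mask the three remaining phenols as benzyl ethers, take ring A back to its methyl enol ether and then to the symmetric dione, then cut C2–C1 and C4–C5. This leaves a methyl ketone (C4–C3–C2 with its benzyl group) and an α-benzyl enoate (C5–C6–C1 with the bridge).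
- Forward: the enoate is built by phosphonate alkylation and Horner–Wadsworth–Emmons olefination (C6=C1). Ring A, the only ring made, then closes in one operation by Michael addition followed by Claisen acylation.
- The OH/OMe distinction comes from O-methylating the symmetric dione once, as its enol ether, before dehydrogenation to the phenol; hydrogenolysis ends the route.
- Stereochemistry: the target has no stereogenic element. The sp3 centres that appear at C1, C2 and C6 of the dione are transient and vanish on aromatisation.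

Key step: step 6

Remark on the chemistry: the target is achiral (no stereocentre, stereogenic axis or stereogenic double bond), so "single enantiomer" is read as the compound as drawn. All sp3 intermediates are used as racemates or diastereomer mixtures.

**Step 1**
Reactants: 1 raspberry ketone [4-(4-hydroxyphenyl)butan-2-one]
Product: 2 4-[4-(benzyloxy)phenyl]butan-2-one
Conditions: BnBr, K2CO3, acetone, reflux
Reagents that add atoms: benzyl bromide, BrCc1ccccc1
Why: Williamson ether synthesis, in which carbonate deprotonates only the phenol, so the ketone α-positions should stay untouched.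

**Step 2**
Reactants: 3 3-(3-hydroxyphenyl)propanoic acid
Product: 4 benzyl 3-[3-(benzyloxy)phenyl]propanoate
Conditions: BnBr (2.4 equiv), K2CO3, DMF, rt → 50 °C
Reagents that add atoms: benzyl bromide, BrCc1ccccc1
Why: Williamson etherification of the phenoxide and O-alkylation of the carboxylate should occur under the same conditions and protect both acidic groups in one operation.

**Step 3**
Reactants: 4 benzyl 3-[3-(benzyloxy)phenyl]propanoate
Product: 5 3-[3-(benzyloxy)phenyl]propanal
Conditions: DIBAL-H (1.1 equiv), CH2Cl2, −78 °C; MeOH quench, aq. Rochelle salt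
Reagents that add atoms: none
Why: DIBAL-H partial reduction of an ester, in which the aluminium hemiacetal is stable at −78 °C and releases the aldehyde only on work-up.

**Step 4**
Reactants: 6 trimethyl phosphonoacetate; 7 4-(benzyloxy)benzyl chloride
Product: 8 methyl 3-[4-(benzyloxy)phenyl]-2-(dimethoxyphosphoryl)propanoate (racemic)
Conditions: NaH, DMF, 0 °C → rt, 6 in excess (1.5 equiv)
Reagents that add atoms: none
Why: SN2 C-alkylation of the stabilised phosphonoacetate carbanion by a reactive benzylic chloride, with excess 6 to suppress dialkylation; the new stereocentre is racemic and is lost in step 5.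

**Step 5**
Reactants: 8 methyl 3-[4-(benzyloxy)phenyl]-2-(dimethoxyphosphoryl)propanoate; 5 3-[3-(benzyloxy)phenyl]propanal
Product: 9 methyl (E)-2-[4-(benzyloxy)benzyl]-5-[3-(benzyloxy)phenyl]pent-2-enoate
Conditions: NaH, THF, 0 °C; then 5, 0 °C → rt
Reagents that add atoms: none
Why: Horner–Wadsworth–Emmons olefination of an α-substituted phosphonoacetate with an unbranched aldehyde should give the trisubstituted enoate mainly as the E isomer, and any Z isomer can be carried on because the double-bond geometry is erased in step 6.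

**Step 6**
Reactants: 2 4-[4-(benzyloxy)phenyl]butan-2-one; 9 methyl (E)-2-[4-(benzyloxy)benzyl]-5-[3-(benzyloxy)phenyl]pent-2-enoate
Product: 11 4,6-bis[4-(benzyloxy)benzyl]-5-[2-(3-benzyloxyphenyl)ethyl]cyclohexane-1,3-dione (diastereomer mixture), via acyclic Michael adduct 10 (not isolated)
Conditions: t-BuOK (2.2 equiv), 2 (1.3 equiv), THF, 0 °C → 50 °C; then 1 M HCl
Reagents that add atoms: none
Why: tert-Butoxide reversibly forms the enolates of 2; the more substituted enolate (C2) adds to the β-carbon (C1) of 9 to give the ester enolate of 10, proton transfer moves the charge to the methyl carbon (C4), and this enolate acylates the ester carbon (C5) with loss of methoxide, after which deprotonation of the 1,3-dione to its potassium enolate makes the sequence irreversible. The closest known reaction type is the base-mediated consecutive Michael–Claisen annulation of substituted acetones with α,β-unsaturated esters to cyclohexane-1,3-diones, applied here to a more hindered α,β-disubstituted enoate, which is why the mixture is warmed. Ring A closes by a 6-exo-trig Claisen (Dieckmann-type) acylation. The three sp3 centres formed at C2, C1 and C6 are not controlled; C2 and C6 epimerise under the conditions and all three become sp2 in step 8, so no stereocontrol is needed. The selectivity required is regiochemical (conjugate addition through the benzyl-bearing α-carbon, acylation through the methyl group); it should follow from the thermodynamic preference for the more substituted enolate and the easier acylation at the unhindered methyl carbon, and the reverse order of events (methyl-side acylation first, then 6-endo conjugate addition through the internal carbon) converges on the same dione 11.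

**Step 7**
Reactants: 11 4,6-bis[4-(benzyloxy)benzyl]-5-[2-(3-benzyloxyphenyl)ethyl]cyclohexane-1,3-dione
Product: 12 4,6-bis[4-(benzyloxy)benzyl]-5-[2-(3-benzyloxyphenyl)ethyl]-3-methoxycyclohex-2-en-1-one (diastereomer mixture)
Conditions: MeOH, p-TsOH·H2O (cat.), 3 Å MS, reflux
Reagents that add atoms: methanol, CO
Why: Acid-catalysed enol etherification of a 1,3-dione (vinylogous Fischer esterification), which can give only one constitutional isomer because the identical benzyl groups at C2 and C6 make the two carbonyls constitutionally equivalent.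

**Step 8**
Reactants: 12 4,6-bis[4-(benzyloxy)benzyl]-5-[2-(3-benzyloxyphenyl)ethyl]-3-methoxycyclohex-2-en-1-one
Product: 15 2,4-bis[4-(benzyloxy)benzyl]-3-[2-(3-benzyloxyphenyl)ethyl]-5-methoxyphenol, via silyl dienol ether 13 (not isolated), via cyclohexa-2,5-dienone tautomer 14 (not isolated)
Conditions: LDA (1.2 equiv), THF, −78 °C; TMSCl, −78 → 0 °C; concentrate; Pd(OAc)2 (1.1 equiv), MeCN, rt → 40 °C
Reagents that add atoms: none
Why: Saegusa–Ito oxidation, in which kinetic α'-deprotonation of the vinylogous ester (Stork–Danheiser regiochemistry) and O-silylation give 13, palladation at the α'-carbon and β-hydride elimination give dienone 14, and 14, being the keto tautomer of a phenol, should enolise spontaneously to 15 while the benzyl ethers remain inert.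

**Step 9**
Reactants: 15 2,4-bis[4-(benzyloxy)benzyl]-3-[2-(3-benzyloxyphenyl)ethyl]-5-methoxyphenol
Product: 16 3,3'-dihydroxy-2,6-bis(4-hydroxybenzyl)-5-methoxybibenzyl [2,4-bis(4-hydroxybenzyl)-3-[2-(3-hydroxyphenyl)ethyl]-5-methoxyphenol]
Conditions: H2 (1 atm), 10% Pd/C, EtOAc/MeOH, rt
Reagents that add atoms: none
Why: Palladium-catalysed hydrogenolysis should cleave the three aryl benzyl ethers, whereas the diarylmethane and bibenzyl C–C bonds and the aryl methyl ether are inert under these mild conditions.

**Compound list**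
1 | raspberry ketone, 4-(4-hydroxyphenyl)butan-2-one | CC(=O)CCc1ccc(O)cc1 | starting material
2 | 4-[4-(benzyloxy)phenyl]butan-2-one | CC(=O)CCc1ccc(OCc2ccccc2)cc1 | intermediate
3 | 3-(3-hydroxyphenyl)propanoic acid | OC(=O)CCc1cccc(O)c1 | starting material
4 | benzyl 3-[3-(benzyloxy)phenyl]propanoate | O=C(CCc1cccc(OCc2ccccc2)c1)OCc1ccccc1 | intermediate
5 | 3-[3-(benzyloxy)phenyl]propanal | O=CCCc1cccc(OCc2ccccc2)c1 | intermediate
6 | trimethyl phosphonoacetate | COC(=O)CP(=O)(OC)OC | starting material
7 | 4-(benzyloxy)benzyl chloride | ClCc1ccc(OCc2ccccc2)cc1 | starting material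
8 | methyl 3-[4-(benzyloxy)phenyl]-2-(dimethoxyphosphoryl)propanoate (racemic) | COC(=O)C(Cc1ccc(OCc2ccccc2)cc1)P(=O)(OC)OC | intermediate
9 | methyl (E)-2-[4-(benzyloxy)benzyl]-5-[3-(benzyloxy)phenyl]pent-2-enoate | COC(=O)/C(Cc1ccc(OCc2ccccc2)cc1)=C/CCc1cccc(OCc2ccccc2)c1 | intermediate
10 | methyl 2,4-bis[4-(benzyloxy)benzyl]-3-[2-(3-benzyloxyphenyl)ethyl]-5-oxohexanoate (diastereomer mixture, not isolated) | COC(=O)C(Cc1ccc(OCc2ccccc2)cc1)C(CCc1cccc(OCc2ccccc2)c1)C(Cc1ccc(OCc2ccccc2)cc1)C(C)=O | intermediate
11 | 4,6-bis[4-(benzyloxy)benzyl]-5-[2-(3-benzyloxyphenyl)ethyl]cyclohexane-1,3-dione (diastereomer mixture) | O=C1CC(=O)C(Cc2ccc(OCc3ccccc3)cc2)C(CCc2cccc(OCc3ccccc3)c2)C1Cc1ccc(OCc2ccccc2)cc1 | intermediate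
12 | 4,6-bis[4-(benzyloxy)benzyl]-5-[2-(3-benzyloxyphenyl)ethyl]-3-methoxycyclohex-2-en-1-one (diastereomer mixture) | COC1=CC(=O)C(Cc2ccc(OCc3ccccc3)cc2)C(CCc2cccc(OCc3ccccc3)c2)C1Cc1ccc(OCc2ccccc2)cc1 | intermediate
13 | 1,5-bis[4-(benzyloxy)benzyl]-6-[2-(3-benzyloxyphenyl)ethyl]-4-methoxy-2-(trimethylsilyloxy)cyclohexa-1,3-diene (not isolated) | COC1=CC(O[Si](C)(C)C)=C(Cc2ccc(OCc3ccccc3)cc2)C(CCc2cccc(OCc3ccccc3)c2)C1Cc1ccc(OCc2ccccc2)cc1 | intermediate
14 | 2,4-bis[4-(benzyloxy)benzyl]-3-[2-(3-benzyloxyphenyl)ethyl]-5-methoxycyclohexa-2,5-dien-1-one (not isolated) | COC1=CC(=O)C(Cc2ccc(OCc3ccccc3)cc2)=C(CCc2cccc(OCc3ccccc3)c2)C1Cc1ccc(OCc2ccccc2)cc1 | intermediate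
15 | 2,4-bis[4-(benzyloxy)benzyl]-3-[2-(3-benzyloxyphenyl)ethyl]-5-methoxyphenol | COc1cc(O)c(Cc2ccc(OCc3ccccc3)cc2)c(CCc2cccc(OCc3ccccc3)c2)c1Cc1ccc(OCc2ccccc2)cc1 | intermediate
16 | 3,3'-dihydroxy-2,6-bis(4-hydroxybenzyl)-5-methoxybibenzyl | COc1cc(O)c(Cc2ccc(O)cc2)c(CCc2cccc(O)c2)c1Cc1ccc(O)cc1 | target

**Step count**
Total: 9 steps. Longest linear sequence: 7 steps (3 → 4 → 5 → 9 → 11 → 12 → 15 → 16; steps 2, 3, 5, 6, 7, 8, 9).

**Steps most likely to fail**

Step 6. The conjugate addition joins a secondary enolate carbon to the β-carbon of an α,β-disubstituted enoate. It may therefore be slow enough for enoate deconjugation, ketone self-condensation or conjugate addition through the methyl carbon to compete. The fallback removes the α-benzyl group from the acceptor and introduces the C6 benzyl group afterwards. Aldehyde 5 and phosphonate 6 (NaH, THF) would give methyl (E)-5-[3-(benzyloxy)phenyl]pent-2-enoate F1, a β-monosubstituted acrylate of the class for which this annulation is established. Annulation of F1 with ketone 2 (t-BuOK, THF) would pass through methyl 4-[4-(benzyloxy)benzyl]-3-[2-(3-benzyloxyphenyl)ethyl]-5-oxohexanoate F2 and give 4-[4-(benzyloxy)benzyl]-5-[2-(3-benzyloxyphenyl)ethyl]cyclohexane-1,3-dione F3, with the same C2–C1 and C4–C5 bonds formed. The dianion of F3 (LDA, 2.2 equiv, THF/HMPA, −78 → 0 °C) should form at the unsubstituted C6 methylene; alkylation with chloride 7 returns to dione 11.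

Step 8. Palladation and β-hydride elimination at the fully substituted α'-carbon of the electron-rich silyl dienol ether may be sluggish, and the dienol ether may hydrolyse back to 12 first. The fallback replaces the palladium-mediated dehydrosilylation by a selenoxide syn-elimination. From 12, LDA (THF, −78 °C) and PhSeCl would give 4,6-bis[4-(benzyloxy)benzyl]-5-[2-(3-benzyloxyphenyl)ethyl]-3-methoxy-6-(phenylselanyl)cyclohex-2-en-1-one F4. Oxidation with H2O2/pyridine (CH2Cl2, 0 °C) would give the corresponding selenoxide, 4,6-bis[4-(benzyloxy)benzyl]-5-[2-(3-benzyloxyphenyl)ethyl]-3-methoxy-6-(phenylseleninyl)cyclohex-2-en-1-one F5. F5 should eliminate at or below room temperature to dienone 14, which tautomerises to phenol 15, where the route is rejoined. Excess peroxide and pyridine are meant to keep electrophilic selenium away from the activated C4 position of the new phenol.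

Step 3. Over-reduction to the primary alcohol may occur if the aluminium hemiacetal collapses before the quench, and the enolisable aldehyde may self-condense during work-up. The fallback separates reduction and oxidation. From 4, LiAlH4 (THF, 0 °C) would give 3-[3-(benzyloxy)phenyl]propan-1-ol F6. Dess–Martin periodinane (CH2Cl2, rt) or a Swern oxidation would then return aldehyde 5.

**Further compounds**
F1 | step 6 | methyl (E)-5-[3-(benzyloxy)phenyl]pent-2-enoate | COC(=O)/C=C/CCc1cccc(OCc2ccccc2)c1
F2 | step 6 | methyl 4-[4-(benzyloxy)benzyl]-3-[2-(3-benzyloxyphenyl)ethyl]-5-oxohexanoate | COC(=O)CC(CCc1cccc(OCc2ccccc2)c1)C(Cc1ccc(OCc2ccccc2)cc1)C(C)=O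
F3 | step 6 | 4-[4-(benzyloxy)benzyl]-5-[2-(3-benzyloxyphenyl)ethyl]cyclohexane-1,3-dione | O=C1CC(=O)C(Cc2ccc(OCc3ccccc3)cc2)C(CCc2cccc(OCc3ccccc3)c2)C1
F4 | step 8 | 4,6-bis[4-(benzyloxy)benzyl]-5-[2-(3-benzyloxyphenyl)ethyl]-3-methoxy-6-(phenylselanyl)cyclohex-2-en-1-one | COC1=CC(=O)C(Cc2ccc(OCc3ccccc3)cc2)([Se]c2ccccc2)C(CCc2cccc(OCc3ccccc3)c2)C1Cc1ccc(OCc2ccccc2)cc1
F5 | step 8 | 4,6-bis[4-(benzyloxy)benzyl]-5-[2-(3-benzyloxyphenyl)ethyl]-3-methoxy-6-(phenylseleninyl)cyclohex-2-en-1-one | COC1=CC(=O)C(Cc2ccc(OCc3ccccc3)cc2)([Se](=O)c2ccccc2)C(CCc2cccc(OCc3ccccc3)c2)C1Cc1ccc(OCc2ccccc2)cc1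
F6 | step 3 | 3-[3-(benzyloxy)phenyl]propan-1-ol | OCCCc1cccc(OCc2ccccc2)c1
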